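A direct plan would build one common resorcylate, methyl 2,4-dihydroxy-5,6-dimethylbenzoate (A1), by Michael–Dieckmann annulation of a malonate with an enone and Br2 aromatisation, and use it for both halves.
A sulfonium-ylide [2,3]-shift would mask a formyl group at C3 as the dithiane A2; one portion would be benzylated, O-methylated and desulfurised/debenzylated with Raney Ni to the phenol half.
The other portion would be unmasked with HgCl2 and saponified to 3-formyl-2,4-dihydroxy-5,6-dimethylbenzoic acid (A3), and (CF3CO)2O would esterify A3 with the phenol half.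
Weak point 1, the closing esterification: a 2,6-disubstituted acid with a free aldehyde and two free OH groups would have to acylate a di-ortho-methyl phenol, so self-acylation, oligomers and decarboxylation would threaten the most advanced material in the last step.
Weak point 2, the handling of the formyl carbon: it would enter early at −70 °C as a thioacetal and then need a mercury unmasking and a hindered saponification beside a free aldehyde, three operations for one carbon.
Weak point 3, the run-up: two ring-forming steps would be spent just to reach the simple arene A1, followed by protecting-group and sulfur traffic that would turn a formyl equivalent into a methyl group and build nothing.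

**Retrosynthetic overview**
Ring A (the benzoyl ring: C1 carboxyl, C2 and C4 OH, C3 CHO, C5 and C6 methyl) is read as a folded tetraketide and is grown on the ring B oxygen instead of being esterified: diketo-dioxinone 11 is a masked 6-methyl-3,5,7-trioxooctanoyl ketene.
Key disconnections: the depside C(=O)–O bond (ketene capture by phenol 6) and the C1–C6 bond of ring A (aldol–dehydration), both made in one operation; then the C3–CHO bond by Rieche formylation.
Ring order: ring B comes ready-made in the fragrance chemical 1 (one C-methyl and one O-methyl are added), ring A closes in step 7, and the formyl group enters last at the only aromatic C–H of the molecule.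
By design there is no free β-resorcylic acid, no activation of a hindered acid (the acylating carbon is an sp ketene carbon without ortho substituents), no thioacetal, no mercury and no saponification; 11 costs two steps from a commercial dioxinone.

Key step: step 7

Remark: methyl 2,4-dihydroxy-3,6-dimethylbenzoate (1) and 2,2,6-trimethyl-4H-1,3-dioxin-4-one (7) are assumed to be purchased; ring A is the acyl ring and ring B the phenol ring, each numbered from the carbon that bears its carboxyl carbon.

Step 1
Reactants: 1 methyl 2,4-dihydroxy-3,6-dimethylbenzoate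
Product: 2 methyl 5-formyl-2,4-dihydroxy-3,6-dimethylbenzoate
Conditions: Cl2CHOMe (1.5 equiv), TiCl4 (3 equiv), CH2Cl2, −10 °C to rt; then 1 M HCl
Reagents that add atoms: dichloromethyl methyl ether, COC(Cl)Cl; water, O
Why: Rieche formylation (electrophilic aromatic substitution by the TiCl4-activated chloro(methoxy)methyl cation) can only strike C5, the single free ring position, which is ortho to the 4-OH and para to the 2-OH.

Step 2
Reactants: 2 methyl 5-formyl-2,4-dihydroxy-3,6-dimethylbenzoate
Product: 3 methyl 2,4-dihydroxy-3,5,6-trimethylbenzoate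
Conditions: Et3SiH (3 equiv), CF3CO2H–CH2Cl2 (1:1), 0 °C to rt
Reagents that add atoms: none
Why: Ionic hydrogenation should deoxygenate CHO to CH3 because the protonated aldehyde and then the benzylic cation, both stabilised by the ortho and para hydroxy groups, each accept hydride from the silane, while the ester is inert.

Step 3
Reactants: 3 methyl 2,4-dihydroxy-3,5,6-trimethylbenzoate
Product: 5 methyl 4-(benzyloxy)-2-methoxy-3,5,6-trimethylbenzoate, via monobenzyl ether 4 (not isolated)
Conditions: BnBr (1.05 equiv), K2CO3 (3 equiv), DMF, rt; then MeI (3 equiv), 50 °C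
Reagents that add atoms: benzyl bromide, BrCc1ccccc1; iodomethane, CI
Why: Two-stage Williamson etherification, in which the non-chelated and more acidic 4-OH (para to the ester) should be benzylated at room temperature and the ester-chelated 2-OH methylated only on warming with excess MeI.

Step 4
Reactants: 5 methyl 4-(benzyloxy)-2-methoxy-3,5,6-trimethylbenzoate
Product: 6 methyl 4-hydroxy-2-methoxy-3,5,6-trimethylbenzoate
Conditions: H2 (1 atm), Pd/C (10%), EtOAc, rt
Reagents that add atoms: none
Why: Catalytic hydrogenolysis should cleave the benzyl aryl ether and leave the methyl ether, the ester and the fully substituted arene untouched.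

Step 5
Reactants: 7 2,2,6-trimethyl-4H-1,3-dioxin-4-one; 8 propanoyl chloride
Product: 9 2,2-dimethyl-6-(2-oxobutyl)-4H-1,3-dioxin-4-one
Conditions: 7 (2.0 equiv), LiN(SiMe3)2 (2.0 equiv), THF, −78 °C; then 8 (1.0 equiv), −78 °C; aq. NH4Cl
Reagents that add atoms: none
Why: Crossed Claisen-type C-acylation of the γ-lithium dienolate of the dioxinone by the acid chloride, in which the second equivalent of dienolate takes up the acidic proton of the product so that no second acylation should occur.

Step 6
Reactants: 9 2,2-dimethyl-6-(2-oxobutyl)-4H-1,3-dioxin-4-one; 10 N-methoxy-N-methylacetamide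
Product: 11 2,2-dimethyl-6-(3-methyl-2,4-dioxopentyl)-4H-1,3-dioxin-4-one
Conditions: LiN(iPr)2 (2.2 equiv), THF, −78 °C; then 10 (1.2 equiv), −78 to −20 °C; then aq. HCl (pH 3)
Reagents that add atoms: none
Why: Claisen condensation of a dicarbonyl dianion, in which the second deprotonation at the ethyl CH2 gives the more basic carbanion that alone should attack the N-methoxy-N-methylamide, whose chelated tetrahedral adduct holds until work-up and prevents over-addition.

Step 7
Reactants: 11 2,2-dimethyl-6-(3-methyl-2,4-dioxopentyl)-4H-1,3-dioxin-4-one; 6 methyl 4-hydroxy-2-methoxy-3,5,6-trimethylbenzoate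
Product: 15 methyl 4-[(2,4-dihydroxy-5,6-dimethylbenzoyl)oxy]-2-methoxy-3,5,6-trimethylbenzoate, via acylketene 12 (not isolated), via aryl triketoester 13 (not isolated), via cyclic aldol 14 (not isolated)
Conditions: 6 (1.0 equiv, 0.5 M), 11 (1.5 equiv, added in portions), PhMe, 110 °C (acetone distilled off); cool, Et3N (1.5 equiv), rt; then 1 M HCl
Reagents that add atoms: none
Why: Heating should make dioxinone 11 lose acetone by a retro-hetero-Diels–Alder reaction to acylketene 12, whose unhindered sp carbon is attacked by the di-ortho-methyl phenol 6 to give aryl 6-methyl-3,5,7-trioxooctanoate 13, and Et3N should then fold 13 by intramolecular aldol addition of chain C2 (the CH2 between ester and ketone) to the C7 methyl ketone, followed by dehydration and enolisation of 14 to ring A. The closest known reaction types are the acetoacetylation of phenols with 2,2,6-trimethyl-4H-1,3-dioxin-4-one and the biomimetic aromatisation of dioxinone-masked 3,5,7-triketo esters to resorcylates. Ring A closes in the 6-(enolendo)-exo-trig mode by forming its C1–C6 bond, and aromatisation makes the closure irreversible. No stereocentre has to be controlled, because the sp3 centres of 13 and 14 are erased on aromatisation. The step needs intermolecular O–H capture of 12 to beat O-acylation by its own enol (pyranone formation), which the high concentration of 6 and the excess of cheap 11 should secure. It also needs the C2-to-C7 aldol to beat lactonisation and other aldol modes: C2 is far more acidic than the terminal methyl, the more acidic C4 and C6 could only close four-membered rings, and the two ortho methyl groups of ring B shield the aryl ester carbonyl from the enolate oxygens.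

Step 8
Reactants: 15 methyl 4-[(2,4-dihydroxy-5,6-dimethylbenzoyl)oxy]-2-methoxy-3,5,6-trimethylbenzoate
Product: 16 methyl 4-[(3-formyl-2,4-dihydroxy-5,6-dimethylbenzoyl)oxy]-2-methoxy-3,5,6-trimethylbenzoate
Conditions: Cl2CHOMe (1.5 equiv), TiCl4 (3 equiv), CH2Cl2, −20 to 0 °C; then 1 M HCl, 0 °C
Reagents that add atoms: dichloromethyl methyl ether, COC(Cl)Cl; water, O
Why: Rieche formylation should be regiospecific because C3 of ring A is the only aromatic C–H of 15 and lies between two titanium-binding hydroxy groups, ring B is hexasubstituted, and the aldehyde emerges hydrogen-bonded to both neighbouring OH groups.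

**Compound list**
1 | methyl 2,4-dihydroxy-3,6-dimethylbenzoate | COC(=O)c1c(C)cc(O)c(C)c1O | starting material
2 | methyl 5-formyl-2,4-dihydroxy-3,6-dimethylbenzoate | COC(=O)c1c(C)c(C=O)c(O)c(C)c1O | intermediate
3 | methyl 2,4-dihydroxy-3,5,6-trimethylbenzoate | COC(=O)c1c(C)c(C)c(O)c(C)c1O | intermediate
4 | methyl 4-(benzyloxy)-2-hydroxy-3,5,6-trimethylbenzoate | COC(=O)c1c(C)c(C)c(OCc2ccccc2)c(C)c1O | intermediate
5 | methyl 4-(benzyloxy)-2-methoxy-3,5,6-trimethylbenzoate | COC(=O)c1c(C)c(C)c(OCc2ccccc2)c(C)c1OC | intermediate
6 | methyl 4-hydroxy-2-methoxy-3,5,6-trimethylbenzoate | COC(=O)c1c(C)c(C)c(O)c(C)c1OC | intermediate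
7 | 2,2,6-trimethyl-4H-1,3-dioxin-4-one | CC1=CC(=O)OC(C)(C)O1 | starting material
8 | propanoyl chloride | CCC(=O)Cl | starting material
9 | 2,2-dimethyl-6-(2-oxobutyl)-4H-1,3-dioxin-4-one | CCC(=O)CC1=CC(=O)OC(C)(C)O1 | intermediate
10 | N-methoxy-N-methylacetamide | CC(=O)N(C)OC | starting material
11 | 2,2-dimethyl-6-(3-methyl-2,4-dioxopentyl)-4H-1,3-dioxin-4-one (racemic, enolisable) | CC(=O)C(C)C(=O)CC1=CC(=O)OC(C)(C)O1 | intermediate
12 | 6-methyloct-1-ene-1,3,5,7-tetrone (acylketene, racemic) | CC(=O)C(C)C(=O)CC(=O)C=C=O | intermediate
13 | methyl 2-methoxy-3,5,6-trimethyl-4-[(6-methyl-3,5,7-trioxooctanoyl)oxy]benzoate (racemic) | COC(=O)c1c(C)c(C)c(OC(=O)CC(=O)CC(=O)C(C)C(C)=O)c(C)c1OC | intermediate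
14 | methyl 4-[(2-hydroxy-2,3-dimethyl-4,6-dioxocyclohexane-1-carbonyl)oxy]-2-methoxy-3,5,6-trimethylbenzoate (diastereomer mixture) | COC(=O)c1c(C)c(C)c(OC(=O)C2C(=O)CC(=O)C(C)C2(C)O)c(C)c1OC | intermediate
15 | methyl 4-[(2,4-dihydroxy-5,6-dimethylbenzoyl)oxy]-2-methoxy-3,5,6-trimethylbenzoate | COC(=O)c1c(C)c(C)c(OC(=O)c2c(C)c(C)c(O)cc2O)c(C)c1OC | intermediate
16 | methyl 4-[(3-formyl-2,4-dihydroxy-5,6-dimethylbenzoyl)oxy]-2-methoxy-3,5,6-trimethylbenzoate | COC(=O)c1c(C)c(C)c(OC(=O)c2c(C)c(C)c(O)c(C=O)c2O)c(C)c1OC | target

Total step count: 8. Longest linear sequence: 6 (steps 1, 2, 3, 4, 7, 8).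

**Steps most likely to fail**

Step 7. Capture of the acylketene by the hindered phenol may lose out to O-acylation by the ketene's own enol, or the aryl β-ketoester may expel phenoxide before the aldol closes. The fallback sets out from 11 and closes ring A first. Et3N in CH2Cl2 at rt should give, by aldol–dehydration with the dioxinone ring intact, 7-hydroxy-2,2,5,6-tetramethyl-4H-1,3-benzodioxin-4-one F1. Irradiation of F1 at 300 nm in CH2Cl2 with an excess of phenol 6 should then release acetone and a quinoketene that 6 captures (photochemical salicylate acylation). The fallback returns to the route at 15.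

Step 6. Proton transfer to the dianion or O-acylation may erode the Claisen condensation at the secondary carbanion. The fallback sets out from 9 and replaces acylation by aldol addition and oxidation. The same dianion (LiN(iPr)2, 2.2 equiv, THF, −78 °C) would be added to acetaldehyde to give 6-(4-hydroxy-3-methyl-2-oxopentyl)-2,2-dimethyl-4H-1,3-dioxin-4-one F2 as a diastereomer mixture of no consequence. Dess–Martin oxidation (NaHCO3, CH2Cl2) of F2 would return to the route at 11.

Step 8. The strong Lewis acid may cleave the depside ester or the ortho-methoxy group of ring B, or the attack between two OH groups may stall. The fallback sets out from 15 and brings the carbon in at the alcohol oxidation level.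
- PhB(OH)2, paraformaldehyde and catalytic propanoic acid in refluxing toluene (water removed) should give, by boron-templated ortho-hydroxymethylation, methyl 4-[(5-hydroxy-7,8-dimethyl-2-phenyl-4H-1,3,2-benzodioxaborinine-6-carbonyl)oxy]-2-methoxy-3,5,6-trimethylbenzoate F3.
- Hydrolysis of F3 in aqueous THF should free methyl 4-{[2,4-dihydroxy-3-(hydroxymethyl)-5,6-dimethylbenzoyl]oxy}-2-methoxy-3,5,6-trimethylbenzoate F4.
- MnO2 in CH2Cl2 should oxidise the benzylic alcohol of F4 and return to the route at 16.

Further compounds
F1 | step 7 | 7-hydroxy-2,2,5,6-tetramethyl-4H-1,3-benzodioxin-4-one | CC1(C)OC(=O)c2c(C)c(C)c(O)cc2O1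
F2 | step 6 | 6-(4-hydroxy-3-methyl-2-oxopentyl)-2,2-dimethyl-4H-1,3-dioxin-4-one (diastereomer mixture) | CC(O)C(C)C(=O)CC1=CC(=O)OC(C)(C)O1
F3 | step 8 | methyl 4-[(5-hydroxy-7,8-dimethyl-2-phenyl-4H-1,3,2-benzodioxaborinine-6-carbonyl)oxy]-2-methoxy-3,5,6-trimethylbenzoate | COC(=O)c1c(C)c(C)c(OC(=O)c2c(C)c(C)c3OB(c4ccccc4)OCc3c2O)c(C)c1OC
F4 | step 8 | methyl 4-{[2,4-dihydroxy-3-(hydroxymethyl)-5,6-dimethylbenzoyl]oxy}-2-methoxy-3,5,6-trimethylbenzoate | COC(=O)c1c(C)c(C)c(OC(=O)c2c(C)c(C)c(O)c(CO)c2O)c(C)c1OC
A1 | direct plan | methyl 2,4-dihydroxy-5,6-dimethylbenzoate | COC(=O)c1c(O)cc(O)c(C)c1C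
A2 | direct plan | methyl 3-(1,3-dithian-2-yl)-2,4-dihydroxy-5,6-dimethylbenzoate | COC(=O)c1c(O)c(C2SCCCS2)c(O)c(C)c1C
A3 | direct plan | 3-formyl-2,4-dihydroxy-5,6-dimethylbenzoic acid | OC(=O)c1c(O)c(C=O)c(O)c(C)c1C
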